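**Assumption:** the SMILES has no stereodescriptor and the molecule has no stereocentre; the hindered C3–N1' axis is unassigned, so the compound is made as drawn (as the racemate if the axis proves configurationally stable). "Indole A" is the NH-indole half, "indole B" the N-linked half.

## Retrosynthetic overview

1. Rings are closed in the order: pyrrole ring of indole B first, pyrrole ring of indole A last.
2. The C2–SMe of indole A arises by a 1,2-shift of SMe from C3 in a 3-(methylsulfanyl)-3-(indol-1-yl)-3H-indole, which comes from N1–C2 condensation of an ortho-amino aryl acetal.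
3. Key C–C bond (C3–C3a of indole A): azasulfonium-ylide [2,3] shift between N-chloro-3,4,5-tribromoaniline (a polarity-reversed aniline) and a sulfide that already carries indole B. This joins an aniline ortho carbon and an aldehyde α-carbon, both natively nucleophilic.
4. The C3–N1' bond: N-alkylation of indole B by MeS–CHCl–CH(OMe)2, an enolonium equivalent of acetaldehyde.
5. Indole B: 2-bromoindole from a 3-(methylsulfanyl)oxindole (POBr3), itself from 3,5-dibromoaniline and ethyl (methylsulfanyl)acetate by the same ylide shift.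

## Route

**Step 1**
Reactants: 1 3,5-dibromoaniline; 2 ethyl 2-(methylsulfanyl)acetate
Product: 6 4,6-dibromo-3-(methylsulfanyl)-1,3-dihydro-2H-indol-2-one (racemic), via N-chloroaniline 3 (not isolated), via azasulfonium chloride 4 (not isolated), via amino ester 5 (not isolated)
Conditions: t-BuOCl, CH2Cl2, −65 °C; then 2, −65 °C; then Et3N, −65 °C → rt; then 2 M aq HCl, Et2O, rt
Reagents that add atoms: none
Why: Gassman oxindole synthesis, in which N-chlorination reverses the polarity of the aniline, sulfide 2 adds at nitrogen to give 4, Et3N forms the ester-stabilised sulfur ylide, its [2,3]-sigmatropic (Sommelet–Hauser) shift joins the ester α-carbon to the ring ortho carbon, and acid closes the lactam; the two ortho positions of 1 are equivalent, so only the 4,6-dibromo isomer can form, and the racemic C3 centre is removed in step 2.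

**Step 2**
Reactants: 6 4,6-dibromo-3-(methylsulfanyl)-1,3-dihydro-2H-indol-2-one
Product: 7 2,4,6-tribromo-3-(methylsulfanyl)-1H-indole
Conditions: POBr3 (1.5 equiv), ClCH2CH2Cl, 80 °C; ice-water quench
Reagents that add atoms: phosphorus oxybromide, O=P(Br)(Br)Br
Why: Vilsmeier-type deoxybromination of a lactam, in which the 2-hydroxyindole tautomer is O-phosphorylated, bromide displaces the phosphate at C2 and loss of the C3 proton aromatises, so bromine goes to C2 without an electrophilic bromination that could move or oxidise the sulfide.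

**Step 3**
Reactants: 7 2,4,6-tribromo-3-(methylsulfanyl)-1H-indole; 8 1,1-dimethoxy-2-(methylsulfanyl)ethane
Product: 11 2,4,6-tribromo-1-[2,2-dimethoxy-1-(methylsulfanyl)ethyl]-3-(methylsulfanyl)-1H-indole (racemic), via chloro sulfide 9 (not isolated), via sodium indolide 10 (not isolated)
Conditions: 8, NCS, CH2Cl2, 0 °C → rt, filter, concentrate (crude 9); 7, NaH, DMF, 0 °C; add crude 9, 0 °C → rt
Reagents that add atoms: none
Why: NCS converts 8 through its chlorosulfonium salt (Pummerer-type α-chlorination) into α-chloro sulfide 9, an acetaldehyde α-cation (enolonium) equivalent, which alkylates sodium indolide 10 at nitrogen because C3 is blocked and DMF favours N-attack; the new N,S-acetal carbon is racemic and becomes sp2 in step 4.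

**Step 4**
Reactants: 11 2,4,6-tribromo-1-[2,2-dimethoxy-1-(methylsulfanyl)ethyl]-3-(methylsulfanyl)-1H-indole; 12 3,4,5-tribromoaniline
Product: 17 2,4,6-tribromo-3-(methylsulfanyl)-1-[4,5,6-tribromo-2-(methylsulfanyl)-1H-indol-3-yl]-1H-indole (target), via N-chloroaniline 13 (not isolated), via azasulfonium chloride 14 (not isolated), via amino acetal 15 (not isolated), via 3H-indole 16 (not isolated)
Conditions: 12 (1.1 equiv), t-BuOCl, CH2Cl2, −65 °C; then 11, −65 °C; then Et3N, −65 °C → rt (40 °C if the rearrangement is slow); then TFA (excess), CH2Cl2, 0 °C → rt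
Reagents that add atoms: none
Why: Proposed new method: N-chloroaniline 13 (polarity-reversed aniline) is attacked by the alkyl sulfide sulfur of 11 (the indole 3-SMe is flanked by two bromines on an electron-poor ring) to give 14, Et3N removes the methine proton (acidified by S+, the indole nitrogen and the acetal), the ylide undergoes a [2,3]-sigmatropic shift to either equivalent ortho carbon to form the C3–C3a bond of 15, TFA closes the ring to 16, and the 3H-indolium ion relieves its crowded quaternary C3 by 1,2-migration of SMe through an episulfonium ion to C2 and loss of H+; the closest known reactions are the Gassman synthesis of 3-methylthio-3H-indoles from α-branched α-thio ketones and the 1,2-sulfenyl (thio-Plancher) migration of 3-sulfenyl-3H-indolium ions, and the racemic centre of 15 and 16 is destroyed on aromatisation.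

## Compound list

1 | 3,5-dibromoaniline | Nc1cc(Br)cc(Br)c1 | starting material
2 | ethyl 2-(methylsulfanyl)acetate | CCOC(=O)CSC | starting material
3 | N-chloro-3,5-dibromoaniline | ClNc1cc(Br)cc(Br)c1 | intermediate
4 | [(3,5-dibromophenyl)amino](2-ethoxy-2-oxoethyl)methylsulfonium chloride | CCOC(=O)C[S+](C)Nc1cc(Br)cc(Br)c1.[Cl-] | intermediate
5 | ethyl 2-(2-amino-4,6-dibromophenyl)-2-(methylsulfanyl)acetate (racemic) | CCOC(=O)C(SC)c1c(N)cc(Br)cc1Br | intermediate
6 | 4,6-dibromo-3-(methylsulfanyl)-1,3-dihydro-2H-indol-2-one (racemic) | CSC1C(=O)Nc2cc(Br)cc(Br)c21 | intermediate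
7 | 2,4,6-tribromo-3-(methylsulfanyl)-1H-indole | CSc1c(Br)[nH]c2cc(Br)cc(Br)c12 | intermediate
8 | 1,1-dimethoxy-2-(methylsulfanyl)ethane ((methylthio)acetaldehyde dimethyl acetal) | COC(CSC)OC | starting material
9 | 1-chloro-2,2-dimethoxy-1-(methylsulfanyl)ethane (racemic) | COC(OC)C(Cl)SC | intermediate
10 | sodium 2,4,6-tribromo-3-(methylsulfanyl)indol-1-ide | CSc1c(Br)[n-]c2cc(Br)cc(Br)c12.[Na+] | intermediate
11 | 2,4,6-tribromo-1-[2,2-dimethoxy-1-(methylsulfanyl)ethyl]-3-(methylsulfanyl)-1H-indole (racemic) | COC(OC)C(SC)n1c(Br)c(SC)c2c(Br)cc(Br)cc21 | intermediate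
12 | 3,4,5-tribromoaniline | Nc1cc(Br)c(Br)c(Br)c1 | starting material
13 | N-chloro-3,4,5-tribromoaniline | ClNc1cc(Br)c(Br)c(Br)c1 | intermediate
14 | {2,2-dimethoxy-1-[2,4,6-tribromo-3-(methylsulfanyl)-1H-indol-1-yl]ethyl}(methyl)[(3,4,5-tribromophenyl)amino]sulfonium chloride | COC(OC)C([S+](C)Nc1cc(Br)c(Br)c(Br)c1)n1c(Br)c(SC)c2c(Br)cc(Br)cc21.[Cl-] | intermediate
15 | 3,4,5-tribromo-2-{2,2-dimethoxy-1-(methylsulfanyl)-1-[2,4,6-tribromo-3-(methylsulfanyl)-1H-indol-1-yl]ethyl}aniline (racemic) | COC(OC)C(SC)(c1c(N)cc(Br)c(Br)c1Br)n1c(Br)c(SC)c2c(Br)cc(Br)cc21 | intermediate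
16 | 4,5,6-tribromo-3-(methylsulfanyl)-3-[2,4,6-tribromo-3-(methylsulfanyl)-1H-indol-1-yl]-3H-indole (racemic) | CSC1(C=Nc2cc(Br)c(Br)c(Br)c21)n1c(Br)c(SC)c2c(Br)cc(Br)cc21 | intermediate
17 | 2,4,6-tribromo-3-(methylsulfanyl)-1-[4,5,6-tribromo-2-(methylsulfanyl)-1H-indol-3-yl]-1H-indole | CSc1[nH]c2cc(Br)c(Br)c(Br)c2c1-n1c(Br)c(SC)c2c(Br)cc(Br)cc21 | target

## Step count and risks

Total step count: 4. Longest linear sequence: 4 steps (1 → 6 → 7 → 11 → 17).

**Step 4 is the most likely to fail.** The N-chloroaniline may bind the wrong sulfur, the ylide may form at S–CH3 instead of the crowded methine, or the shift to a carbon next to bromine may be too hindered. The fallback sets out from 12 and comes back at 16; it builds ring A first with a robust ester-stabilised ylide and makes the C3–N1' bond by substitution. Aniline 12 is N-chlorinated to 13 (t-BuOCl, CH2Cl2, −65 °C) and combined with 2 to give (2-ethoxy-2-oxoethyl)(methyl)[(3,4,5-tribromophenyl)amino]sulfonium chloride F1. Et3N then gives ethyl 2-(6-amino-2,3,4-tribromophenyl)-2-(methylsulfanyl)acetate F2, which lactamises in 2 M HCl/Et2O to 4,5,6-tribromo-3-(methylsulfanyl)-1,3-dihydro-2H-indol-2-one F3. NCS (CH2Cl2, 0 °C) gives 4,5,6-tribromo-3-chloro-3-(methylsulfanyl)-1,3-dihydro-2H-indol-2-one F4, an enolonium equivalent of the oxindole. Sodium indolide 10 (2 equiv, THF/DMF, −40 °C → rt) substitutes it at C3 to give 4,5,6-tribromo-3-(methylsulfanyl)-3-[2,4,6-tribromo-3-(methylsulfanyl)-1H-indol-1-yl]-1,3-dihydro-2H-indol-2-one F5. Partial reduction with i-Bu2AlH (CH2Cl2, −78 → 0 °C) gives the hemiaminal 4,5,6-tribromo-3-(methylsulfanyl)-3-[2,4,6-tribromo-3-(methylsulfanyl)-1H-indol-1-yl]-2,3-dihydro-1H-indol-2-ol F6. In TFA/CH2Cl2 this loses water to give 16, which rearranges to 17 as in step 4.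

**Step 3 is second.** NCS may chlorinate 8 at S–CH3 instead of the methylene, or 9 may decompose before it alkylates. The fallback sets out from 7 (as its sodium salt 10) and comes back at 11; it uses an ester-level electrophile whose chlorination is regiochemically secure. Ester 2 and NCS (CH2Cl2, 0 °C → rt) give ethyl 2-chloro-2-(methylsulfanyl)acetate F7. This alkylates 10 in DMF at 0 °C to give ethyl 2-(methylsulfanyl)-2-[2,4,6-tribromo-3-(methylsulfanyl)-1H-indol-1-yl]acetate F8. i-Bu2AlH (toluene, −78 °C) reduces it to 2-(methylsulfanyl)-2-[2,4,6-tribromo-3-(methylsulfanyl)-1H-indol-1-yl]acetaldehyde F9. MeOH with catalytic TsOH and 3 Å molecular sieves converts the aldehyde into acetal 11.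

**Step 2 is third.** POBr3 and the HBr it releases may attack the sulfide or decompose the acid-sensitive 2-bromoindole. The fallback sets out from 1 and comes back at 7; it builds the indole oxidation level directly and brominates afterwards. Aniline 1 is N-chlorinated to 3 and combined with acetal 8 to give [(3,5-dibromophenyl)amino](2,2-dimethoxyethyl)methylsulfonium chloride F10. Et3N gives 3,5-dibromo-2-[2,2-dimethoxy-1-(methylsulfanyl)ethyl]aniline F11, and 0.5 M HCl in Et2O cyclises it to 4,6-dibromo-3-(methylsulfanyl)-1H-indole F12. NBS (1.0 equiv, CH2Cl2, 0 °C) should then brominate the only free pyrrole position, C2, to give 7. The regiochemistry would need confirming, because a competing sulfur shift would give the 3-bromo-2-(methylsulfanyl) isomer.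

## Further compounds

F1 | step 4 | (2-ethoxy-2-oxoethyl)(methyl)[(3,4,5-tribromophenyl)amino]sulfonium chloride | CCOC(=O)C[S+](C)Nc1cc(Br)c(Br)c(Br)c1.[Cl-]
F2 | step 4 | ethyl 2-(6-amino-2,3,4-tribromophenyl)-2-(methylsulfanyl)acetate (racemic) | CCOC(=O)C(SC)c1c(N)cc(Br)c(Br)c1Br
F3 | step 4 | 4,5,6-tribromo-3-(methylsulfanyl)-1,3-dihydro-2H-indol-2-one (racemic) | CSC1C(=O)Nc2cc(Br)c(Br)c(Br)c21
F4 | step 4 | 4,5,6-tribromo-3-chloro-3-(methylsulfanyl)-1,3-dihydro-2H-indol-2-one (racemic) | CSC1(Cl)C(=O)Nc2cc(Br)c(Br)c(Br)c21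
F5 | step 4 | 4,5,6-tribromo-3-(methylsulfanyl)-3-[2,4,6-tribromo-3-(methylsulfanyl)-1H-indol-1-yl]-1,3-dihydro-2H-indol-2-one (racemic) | CSC1(C(=O)Nc2cc(Br)c(Br)c(Br)c21)n1c(Br)c(SC)c2c(Br)cc(Br)cc21
F6 | step 4 | 4,5,6-tribromo-3-(methylsulfanyl)-3-[2,4,6-tribromo-3-(methylsulfanyl)-1H-indol-1-yl]-2,3-dihydro-1H-indol-2-ol (racemic, mixture of diastereomers) | CSC1(C(O)Nc2cc(Br)c(Br)c(Br)c21)n1c(Br)c(SC)c2c(Br)cc(Br)cc21
F7 | step 3 | ethyl 2-chloro-2-(methylsulfanyl)acetate (racemic) | CCOC(=O)C(Cl)SC
F8 | step 3 | ethyl 2-(methylsulfanyl)-2-[2,4,6-tribromo-3-(methylsulfanyl)-1H-indol-1-yl]acetate (racemic) | CCOC(=O)C(SC)n1c(Br)c(SC)c2c(Br)cc(Br)cc21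
F9 | step 3 | 2-(methylsulfanyl)-2-[2,4,6-tribromo-3-(methylsulfanyl)-1H-indol-1-yl]acetaldehyde (racemic) | O=CC(SC)n1c(Br)c(SC)c2c(Br)cc(Br)cc21
F10 | step 2 | [(3,5-dibromophenyl)amino](2,2-dimethoxyethyl)methylsulfonium chloride | COC(OC)C[S+](C)Nc1cc(Br)cc(Br)c1.[Cl-]
F11 | step 2 | 3,5-dibromo-2-[2,2-dimethoxy-1-(methylsulfanyl)ethyl]aniline (racemic) | COC(OC)C(SC)c1c(N)cc(Br)cc1Br
F12 | step 2 | 4,6-dibromo-3-(methylsulfanyl)-1H-indole | CSc1c[nH]c2cc(Br)cc(Br)c12
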